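**Plan**

- Retrosynthesis: after the three silyl ethers, ring C is cut at C4a–C4, C4–C3 and O1–C2. The pyranone is an aroyl group (C4a–C4=O), an enone (C3=C2) and a vinyl aryl ether (O1–C2) on a phloroglucinol ring A whose two oxygens flanking C4a are equivalent. It therefore maps onto 2-iodophloroglucinol triacetate (C4a–I, future O1), CO (C4) and a ring B arylacetylene (C3, C2).
- The alkyne is cut further at the γ-O–acyl bond (p-coumaric acid), the aryl–alkyne bond (Sonogashira), the Cα–aryl bond (aryl Grignard plus aldehyde) and the Cβ–O aryl ether bond (Mitsunobu on a glycerate).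
- Forward: the glycerate chain is elaborated linearly (Cβ–OAr, Cα–Ar, C≡C, γ-ester, α-silyl ether) and the iodide is made in two steps from phloroglucinol. Ring C, the only ring formed, closes last before global desilylation.
- Stereochemistry: Cβ (S) comes from methyl (R)-glycerate acetonide by Mitsunobu inversion. Cα (R) is set by Felkin–Anh addition of the guaiacyl Grignard reagent anti to the aryloxy group. The E-alkene is carried in from p-coumaric acid.

Key step: step 15

Remark: Cα, Cβ and Cγ denote the benzylic carbinol carbon, the aryloxy-bearing carbon and the CH2O carbon of the arylglycerol chain; the (αR,βS) target is the 1,2-anti (erythro) isomer, and excess Et2NH is assumed to aminolyse all three aryl acetates of ring A during step 15.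

**Route**

Step 1
Reactants: 1 methyl (R)-2,2-dimethyl-1,3-dioxolane-4-carboxylate
Product: 2 methyl (R)-2,3-dihydroxypropanoate
Conditions: Dowex 50W-X8 (H+ form), MeOH, rt
Reagents that add atoms: none
Why: Acid-catalysed acetonide methanolysis (transketalisation to the solvent) should release the diol without touching the methyl ester or the C2 stereocentre, which is not involved.

Step 2
Reactants: 2 methyl (R)-2,3-dihydroxypropanoate
Product: 3 methyl (R)-3-[(tert-butyldimethylsilyl)oxy]-2-hydroxypropanoate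
Conditions: TBSCl (1.05 equiv), imidazole, CH2Cl2, −20 → 0 °C
Reagents that add atoms: tert-butyldimethylsilyl chloride, CC(C)(C)[Si](C)(C)Cl
Why: Sterically controlled silylation with a bulky silyl chloride at low temperature should select the primary hydroxyl over the secondary α-hydroxy-ester hydroxyl.

Step 3
Reactants: 3 methyl (R)-3-[(tert-butyldimethylsilyl)oxy]-2-hydroxypropanoate; 4 4-bromo-2,6-dimethoxyphenol
Product: 5 methyl (S)-2-(4-bromo-2,6-dimethoxyphenoxy)-3-[(tert-butyldimethylsilyl)oxy]propanoate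
Conditions: PPh3, DIAD, toluene, 0 °C → rt
Reagents that add atoms: none
Why: Mitsunobu etherification of an α-hydroxy ester with a phenol proceeds by SN2 displacement of the oxyphosphonium group, so C2 is inverted from R to S and becomes Cβ, the activated α-carbonyl position compensating for the two ortho methoxy groups of the phenol.

Step 4
Reactants: 5 methyl (S)-2-(4-bromo-2,6-dimethoxyphenoxy)-3-[(tert-butyldimethylsilyl)oxy]propanoate
Product: 6 (S)-2-(4-bromo-2,6-dimethoxyphenoxy)-3-[(tert-butyldimethylsilyl)oxy]propanal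
Conditions: i-Bu2AlH (1.1 equiv), CH2Cl2, −78 °C; MeOH, aq. potassium sodium tartrate; used crude at once
Reagents that add atoms: none
Why: Partial ester reduction with i-Bu2AlH should stop at the aldehyde because the aluminium hemiacetal of an α-oxygenated ester persists at −78 °C until work-up, leaving the aryl bromide, the silyl ether and the stereocentre intact.

Step 5
Reactants: 7 4-bromo-2-methoxyphenol
Product: 8 (4-bromo-2-methoxyphenoxy)triisopropylsilane
Conditions: TIPSCl, imidazole, DMF, rt
Reagents that add atoms: triisopropylsilyl chloride, CC(C)[Si](Cl)(C(C)C)C(C)C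
Why: Standard phenol silylation installs an aryl TIPS ether that should tolerate Grignard formation, K2CO3/MeOH and aqueous acetic acid later in the route.

Step 6
Reactants: 8 (4-bromo-2-methoxyphenoxy)triisopropylsilane; 6 (S)-2-(4-bromo-2,6-dimethoxyphenoxy)-3-[(tert-butyldimethylsilyl)oxy]propanal
Product: 10 (1R,2S)-2-(4-bromo-2,6-dimethoxyphenoxy)-3-[(tert-butyldimethylsilyl)oxy]-1-{3-methoxy-4-[(triisopropylsilyl)oxy]phenyl}propan-1-ol (1,2-anti), via arylmagnesium bromide 9 (not isolated)
Conditions: 8, Mg, I2 (cat.), THF, 50 °C; then 6, THF, −78 → −40 °C; aq. NH4Cl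
Reagents that add atoms: none
Why: Grignard addition under polar Felkin–Anh control is expected, since in THF neither the weakly basic, hindered aryloxy oxygen nor the silyl ether should chelate magnesium, so the aryl nucleophile attacks anti to the C–OAr bond past the α-hydrogen and sets Cα as R (1,2-anti), the minor epimer being removed by chromatography.

Step 7
Reactants: 10 the anti bromo carbinol of step 6
Product: 11 (1R,2S)-3-[(tert-butyldimethylsilyl)oxy]-2-{2,6-dimethoxy-4-[(trimethylsilyl)ethynyl]phenoxy}-1-{3-methoxy-4-[(triisopropylsilyl)oxy]phenyl}propan-1-ol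
Conditions: HC≡CSiMe3, PdCl2(PhCN)2 (3 mol %), [HP(t-Bu)3]BF4 (6 mol %), CuI (2 mol %), i-Pr2NH, dioxane, rt
Reagents that add atoms: ethynyltrimethylsilane, C#C[Si](C)(C)C
Why: Sonogashira coupling with the electron-rich tri-tert-butylphosphine ligand should allow zerovalent palladium to insert into the electron-rich aryl bromide at room temperature, and the free carbinol and silyl ethers are spectators.

Step 8
Reactants: 11 the trimethylsilyl alkyne of step 7
Product: 12 (1R,2S)-3-[(tert-butyldimethylsilyl)oxy]-2-(4-ethynyl-2,6-dimethoxyphenoxy)-1-{3-methoxy-4-[(triisopropylsilyl)oxy]phenyl}propan-1-ol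
Conditions: K2CO3 (0.2 equiv), MeOH/THF (1:1), 0 °C
Reagents that add atoms: none
Why: Carbonate-catalysed methanolysis of the C(sp)–Si bond (protodesilylation) is fast at 0 °C, whereas the alkyl TBS ether and the hindered aryl TIPS ether should survive the brief exposure.

Step 9
Reactants: 12 the terminal alkyne of step 8
Product: 13 (1R,2S)-2-(4-ethynyl-2,6-dimethoxyphenoxy)-1-{3-methoxy-4-[(triisopropylsilyl)oxy]phenyl}propane-1,3-diol
Conditions: AcOH/THF/H2O (3:1:1), rt
Reagents that add atoms: none
Why: Mild acid hydrolysis of a primary alkyl TBS ether should leave the acid-stable aryl TIPS ether untouched, and acetic acid is too weak to ionise the benzylic carbinol, so Cα is not at risk.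

Step 10
Reactants: 14 (E)-p-coumaric acid
Product: 16 (E)-3-{4-[(triisopropylsilyl)oxy]phenyl}acrylic acid, via bis-silylated coumarate 15 (not isolated)
Conditions: TIPSCl (2.2 equiv), imidazole, DMF, rt; then K2CO3, THF/MeOH/H2O, rt; 1 M HCl to pH 3
Reagents that add atoms: triisopropylsilyl chloride, CC(C)[Si](Cl)(C(C)C)C(C)C
Why: Silylation of both acidic sites followed by selective hydrolysis of the much more labile silyl ester is the usual way to an O-silyl hydroxycinnamic acid, and the E-alkene is not affected.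

Step 11
Reactants: 13 the diol of step 9; 16 (E)-3-{4-[(triisopropylsilyl)oxy]phenyl}acrylic acid
Product: 17 (2S,3R)-2-(4-ethynyl-2,6-dimethoxyphenoxy)-3-hydroxy-3-{3-methoxy-4-[(triisopropylsilyl)oxy]phenyl}propyl (E)-3-{4-[(triisopropylsilyl)oxy]phenyl}acrylate
Conditions: 16 (1.05 equiv), DCC, DMAP (0.1 equiv), CH2Cl2, −20 → 0 °C
Reagents that add atoms: none
Why: In a Steglich esterification at low temperature with one equivalent of acid, the unhindered primary γ-hydroxyl should be acylated much faster than the secondary benzylic α-hydroxyl flanked by the bulky aryl ether.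

Step 12
Reactants: 17 the γ-coumarate of step 11
Product: 18 (2S,3R)-2-(4-ethynyl-2,6-dimethoxyphenoxy)-3-{3-methoxy-4-[(triisopropylsilyl)oxy]phenyl}-3-[(triethylsilyl)oxy]propyl (E)-3-{4-[(triisopropylsilyl)oxy]phenyl}acrylate
Conditions: Et3SiOTf, 2,6-lutidine, CH2Cl2, −78 °C
Reagents that add atoms: triethylsilyl trifluoromethanesulfonate, CC[Si](CC)(CC)OS(=O)(=O)C(F)(F)F
Why: Silyl triflate silylation of the hindered secondary alcohol masks the α-hydroxyl against γ-to-α acyl migration under the amine bases of step 15, and the TES ether is labile enough to leave with the aryl silyl ethers at the end.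

Step 13
Reactants: 19 phloroglucinol (benzene-1,3,5-triol)
Product: 20 2-iodobenzene-1,3,5-triol
Conditions: I2 (1.0 equiv), NaHCO3, THF/H2O (1:1), 0 °C
Reagents that add atoms: iodine, II
Why: Electrophilic aromatic iodination of the threefold-symmetric triol can give only one mono-iodide, and one equivalent of iodine under bicarbonate buffering should limit over-iodination.

Step 14
Reactants: 20 2-iodobenzene-1,3,5-triol
Product: 21 2-iodobenzene-1,3,5-triyl triacetate
Conditions: Ac2O, pyridine, DMAP (cat.), CH2Cl2, 0 °C → rt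
Reagents that add atoms: acetic anhydride, CC(=O)OC(C)=O
Why: Peracetylation converts the air- and light-sensitive iodotriol into a stable, less electron-rich ortho-iodophenol acetate, the substrate class for which the carbonylative annulation is established.

Step 15
Reactants: 18 the ring B alkyne of step 12; 21 2-iodobenzene-1,3,5-triyl triacetate
Product: 24 (2S,3R)-2-[4-(5,7-dihydroxy-4-oxo-4H-chromen-2-yl)-2,6-dimethoxyphenoxy]-3-{3-methoxy-4-[(triisopropylsilyl)oxy]phenyl}-3-[(triethylsilyl)oxy]propyl (E)-3-{4-[(triisopropylsilyl)oxy]phenyl}acrylate, via ynone 22 (not isolated), via enaminone 23 (not isolated)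
Conditions: CO (1 atm), PdCl2(PPh3)2 (5 mol %), dppp (5 mol %), thiourea (5 mol %), Et2NH (excess), DBU (2 equiv), DMF, 40 °C
Reagents that add atoms: carbon monoxide, [C-]#[O+]
Why: PdCl2(PPh3)2 is reduced in situ to zerovalent palladium, which inserts into the C–I bond of 21; CO insertion gives an aroyl complex of divalent palladium that is alkynylated by 18 (amine-assisted, copper-free) and reductively eliminates ynone 22, forming C4a–C4 and C4–C3. Diethylamine adds to the ynone to give enaminone 23 and aminolyses the flanking acetate, and the freed phenoxide attacks the amine-bearing carbon and expels diethylamine, forming O1–C2. The closest known reaction is the palladium-catalysed carbonylative annulation of ortho-iodophenol acetates with terminal arylacetylenes to flavones under CO with Et2NH. Ring C closes in a 6-endo mode (addition–elimination at the β-carbon of the enaminone), and no stereocentre is formed or touched. The step needs flavone rather than aurone formation, which is secured by keeping the phenol acetylated until the C–C bonds are in place and by routing the closure through the enaminone; it needs no differentiation of the ring A oxygens, because the two acetoxy groups ortho to iodine are equivalent and the third becomes the 7-hydroxyl once excess Et2NH has removed the remaining acetates. The TES and TIPS ethers, the cinnamate ester and the alkyl aryl ether should be inert to CO, the catalyst and the amines at 40 °C.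

Step 16
Reactants: 24 the tris-silyl ether of step 15
Product: 25 (2S,3R)-2-[4-(5,7-dihydroxy-4-oxo-4H-chromen-2-yl)-2,6-dimethoxyphenoxy]-3-hydroxy-3-(4-hydroxy-3-methoxyphenyl)propyl (E)-3-(4-hydroxyphenyl)acrylate (target, αR,βS)
Conditions: Bu4NF/AcOH (1:1, 4 equiv), THF, 0 °C → rt
Reagents that add atoms: none
Why: Fluoride-mediated desilylation buffered with acetic acid should cleave the two aryl TIPS ethers and the secondary TES ether while the near-neutral medium avoids ester cleavage, γ-to-α acyl migration and quinone methide formation, and no stereocentre is touched.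

**Compound list**

1 | methyl (R)-2,2-dimethyl-1,3-dioxolane-4-carboxylate | COC(=O)[C@H]1COC(C)(C)O1 | starting material
2 | methyl (R)-2,3-dihydroxypropanoate | COC(=O)[C@H](O)CO | intermediate
3 | methyl (R)-3-[(tert-butyldimethylsilyl)oxy]-2-hydroxypropanoate | COC(=O)[C@H](O)CO[Si](C)(C)C(C)(C)C | intermediate
4 | 4-bromo-2,6-dimethoxyphenol | COc1cc(Br)cc(OC)c1O | starting material
5 | methyl (S)-2-(4-bromo-2,6-dimethoxyphenoxy)-3-[(tert-butyldimethylsilyl)oxy]propanoate | COC(=O)[C@@H](Oc1c(OC)cc(Br)cc1OC)CO[Si](C)(C)C(C)(C)C | intermediate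
6 | (S)-2-(4-bromo-2,6-dimethoxyphenoxy)-3-[(tert-butyldimethylsilyl)oxy]propanal | O=C[C@@H](Oc1c(OC)cc(Br)cc1OC)CO[Si](C)(C)C(C)(C)C | intermediate
7 | 4-bromo-2-methoxyphenol | COc1cc(Br)ccc1O | starting material
8 | (4-bromo-2-methoxyphenoxy)triisopropylsilane | COc1cc(Br)ccc1O[Si](C(C)C)(C(C)C)C(C)C | intermediate
9 | {3-methoxy-4-[(triisopropylsilyl)oxy]phenyl}magnesium bromide | COc1cc([Mg]Br)ccc1O[Si](C(C)C)(C(C)C)C(C)C | intermediate (not isolated)
10 | (1R,2S)-2-(4-bromo-2,6-dimethoxyphenoxy)-3-[(tert-butyldimethylsilyl)oxy]-1-{3-methoxy-4-[(triisopropylsilyl)oxy]phenyl}propan-1-ol | COc1cc([C@@H](O)[C@H](CO[Si](C)(C)C(C)(C)C)Oc2c(OC)cc(Br)cc2OC)ccc1O[Si](C(C)C)(C(C)C)C(C)C | intermediate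
11 | (1R,2S)-3-[(tert-butyldimethylsilyl)oxy]-2-{2,6-dimethoxy-4-[(trimethylsilyl)ethynyl]phenoxy}-1-{3-methoxy-4-[(triisopropylsilyl)oxy]phenyl}propan-1-ol | COc1cc([C@@H](O)[C@H](CO[Si](C)(C)C(C)(C)C)Oc2c(OC)cc(C#C[Si](C)(C)C)cc2OC)ccc1O[Si](C(C)C)(C(C)C)C(C)C | intermediate
12 | (1R,2S)-3-[(tert-butyldimethylsilyl)oxy]-2-(4-ethynyl-2,6-dimethoxyphenoxy)-1-{3-methoxy-4-[(triisopropylsilyl)oxy]phenyl}propan-1-ol | COc1cc([C@@H](O)[C@H](CO[Si](C)(C)C(C)(C)C)Oc2c(OC)cc(C#C)cc2OC)ccc1O[Si](C(C)C)(C(C)C)C(C)C | intermediate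
13 | (1R,2S)-2-(4-ethynyl-2,6-dimethoxyphenoxy)-1-{3-methoxy-4-[(triisopropylsilyl)oxy]phenyl}propane-1,3-diol | COc1cc([C@@H](O)[C@H](CO)Oc2c(OC)cc(C#C)cc2OC)ccc1O[Si](C(C)C)(C(C)C)C(C)C | intermediate
14 | (E)-p-coumaric acid | O=C(O)/C=C/c1ccc(O)cc1 | starting material
15 | triisopropylsilyl (E)-3-{4-[(triisopropylsilyl)oxy]phenyl}acrylate | CC(C)[Si](OC(=O)/C=C/c1ccc(O[Si](C(C)C)(C(C)C)C(C)C)cc1)(C(C)C)C(C)C | intermediate (not isolated)
16 | (E)-3-{4-[(triisopropylsilyl)oxy]phenyl}acrylic acid | O=C(O)/C=C/c1ccc(O[Si](C(C)C)(C(C)C)C(C)C)cc1 | intermediate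
17 | (2S,3R)-2-(4-ethynyl-2,6-dimethoxyphenoxy)-3-hydroxy-3-{3-methoxy-4-[(triisopropylsilyl)oxy]phenyl}propyl (E)-3-{4-[(triisopropylsilyl)oxy]phenyl}acrylate | COc1cc([C@@H](O)[C@H](COC(=O)/C=C/c2ccc(O[Si](C(C)C)(C(C)C)C(C)C)cc2)Oc2c(OC)cc(C#C)cc2OC)ccc1O[Si](C(C)C)(C(C)C)C(C)C | intermediate
18 | (2S,3R)-2-(4-ethynyl-2,6-dimethoxyphenoxy)-3-{3-methoxy-4-[(triisopropylsilyl)oxy]phenyl}-3-[(triethylsilyl)oxy]propyl (E)-3-{4-[(triisopropylsilyl)oxy]phenyl}acrylate | COc1cc([C@@H](O[Si](CC)(CC)CC)[C@H](COC(=O)/C=C/c2ccc(O[Si](C(C)C)(C(C)C)C(C)C)cc2)Oc2c(OC)cc(C#C)cc2OC)ccc1O[Si](C(C)C)(C(C)C)C(C)C | intermediate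
19 | phloroglucinol (benzene-1,3,5-triol) | Oc1cc(O)cc(O)c1 | starting material
20 | 2-iodobenzene-1,3,5-triol | Oc1cc(O)c(I)c(O)c1 | intermediate
21 | 2-iodobenzene-1,3,5-triyl triacetate | CC(=O)Oc1cc(OC(C)=O)c(I)c(OC(C)=O)c1 | intermediate
22 | ynone: compound 18 carrying a 2,4,6-triacetoxybenzoyl group on the terminal alkyne carbon | COc1cc([C@@H](O[Si](CC)(CC)CC)[C@H](COC(=O)/C=C/c2ccc(O[Si](C(C)C)(C(C)C)C(C)C)cc2)Oc2c(OC)cc(C#CC(=O)c3c(OC(C)=O)cc(OC(C)=O)cc3OC(C)=O)cc2OC)ccc1O[Si](C(C)C)(C(C)C)C(C)C | intermediate (not isolated)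
23 | enaminone: (E)-β-(diethylamino)enone from addition of Et2NH to ynone 22 | COc1cc([C@@H](O[Si](CC)(CC)CC)[C@H](COC(=O)/C=C/c2ccc(O[Si](C(C)C)(C(C)C)C(C)C)cc2)Oc2c(OC)cc(/C(=C\C(=O)c3c(OC(C)=O)cc(OC(C)=O)cc3OC(C)=O)N(CC)CC)cc2OC)ccc1O[Si](C(C)C)(C(C)C)C(C)C | intermediate (not isolated)
24 | (2S,3R)-2-[4-(5,7-dihydroxy-4-oxo-4H-chromen-2-yl)-2,6-dimethoxyphenoxy]-3-{3-methoxy-4-[(triisopropylsilyl)oxy]phenyl}-3-[(triethylsilyl)oxy]propyl (E)-3-{4-[(triisopropylsilyl)oxy]phenyl}acrylate | COc1cc([C@@H](O[Si](CC)(CC)CC)[C@H](COC(=O)/C=C/c2ccc(O[Si](C(C)C)(C(C)C)C(C)C)cc2)Oc2c(OC)cc(-c3cc(=O)c4c(O)cc(O)cc4o3)cc2OC)ccc1O[Si](C(C)C)(C(C)C)C(C)C | intermediate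
25 | (2S,3R)-2-[4-(5,7-dihydroxy-4-oxo-4H-chromen-2-yl)-2,6-dimethoxyphenoxy]-3-hydroxy-3-(4-hydroxy-3-methoxyphenyl)propyl (E)-3-(4-hydroxyphenyl)acrylate | COc1cc([C@@H](O)[C@H](COC(=O)/C=C/c2ccc(O)cc2)Oc2c(OC)cc(-c3cc(=O)c4c(O)cc(O)cc4o3)cc2OC)ccc1O | target

**Step count and risks**

Total step count: 16. Longest linear sequence: 12 steps (steps 1, 2, 3, 4, 6, 7, 8, 9, 11, 12, 15, 16).

Steps most likely to fail:

Step 15. The aroyl–palladium intermediate may be intercepted by diethylamine (amide formation) or the alkyne may couple without CO insertion. Premature deacetylation of the very electron-rich ring may slow oxidative addition and lead to protodeiodination. The amine bases may also partly remove the aryl silyl ethers or leave the 5-acetate in place. The fallback sets out from 18 and replaces CO gas by a preformed acyl donor. Commercial 2,4,6-trihydroxybenzoic acid would be peracetylated (Ac2O, pyridine) to 2,4,6-triacetoxybenzoic acid F1 and converted with oxalyl chloride and catalytic DMF into 2,4,6-triacetoxybenzoyl chloride F2. Acyl Sonogashira coupling of F2 with 18 (PdCl2(PPh3)2, CuI, Et3N, THF, rt) should give ynone 22 directly. Treatment of 22 with excess Et2NH in DMF at 40 °C should then effect conjugate addition, deacetylation and 6-endo closure, returning to the route at 24.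

Step 6. A magnesium chelate between the carbonyl and aryloxy oxygens would favour the syn epimer and erode facial selectivity, and the basic reagent may epimerise the α-aryloxy aldehyde before addition. The fallback sets out from 10 obtained as a mixture of C1 epimers and moves stereocontrol from C–C to C–H bond formation. Dess–Martin oxidation (NaHCO3-buffered, CH2Cl2) should give (S)-2-(4-bromo-2,6-dimethoxyphenoxy)-3-[(tert-butyldimethylsilyl)oxy]-1-{3-methoxy-4-[(triisopropylsilyl)oxy]phenyl}propan-1-one F3. Chelation-controlled reduction with Zn(BH4)2 in Et2O at −20 °C, with zinc bridging the ketone and the α-aryloxy oxygen and hydride arriving from the face of the α-hydrogen, should return the anti carbinol 10.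

Step 11. Discrimination between the primary and the benzylic hydroxyl may be insufficient, giving α-ester or diester. The fallback sets out from 13 and replaces kinetic selection in the acylation by protecting-group differentiation. Bis-silylation (TESCl, imidazole, DMF) should give (1R,2S)-2-(4-ethynyl-2,6-dimethoxyphenoxy)-1-{3-methoxy-4-[(triisopropylsilyl)oxy]phenyl}-1,3-bis[(triethylsilyl)oxy]propane F4. Selective methanolysis of the primary TES ether (PPTS, MeOH/CH2Cl2, −10 °C) should give (2S,3R)-2-(4-ethynyl-2,6-dimethoxyphenoxy)-3-{3-methoxy-4-[(triisopropylsilyl)oxy]phenyl}-3-[(triethylsilyl)oxy]propan-1-ol F5. Steglich esterification of its only free hydroxyl with 16 (DCC, DMAP, CH2Cl2) comes back to the route at 18, bypassing 17 and step 12.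

Further compounds
F1 | step 15 | 2,4,6-triacetoxybenzoic acid | CC(=O)Oc1cc(OC(C)=O)c(C(=O)O)c(OC(C)=O)c1
F2 | step 15 | 2,4,6-triacetoxybenzoyl chloride | CC(=O)Oc1cc(OC(C)=O)c(C(=O)Cl)c(OC(C)=O)c1
F3 | step 6 | (S)-2-(4-bromo-2,6-dimethoxyphenoxy)-3-[(tert-butyldimethylsilyl)oxy]-1-{3-methoxy-4-[(triisopropylsilyl)oxy]phenyl}propan-1-one | COc1cc(C(=O)[C@H](CO[Si](C)(C)C(C)(C)C)Oc2c(OC)cc(Br)cc2OC)ccc1O[Si](C(C)C)(C(C)C)C(C)C
F4 | step 11 | (1R,2S)-2-(4-ethynyl-2,6-dimethoxyphenoxy)-1-{3-methoxy-4-[(triisopropylsilyl)oxy]phenyl}-1,3-bis[(triethylsilyl)oxy]propane | COc1cc([C@@H](O[Si](CC)(CC)CC)[C@H](CO[Si](CC)(CC)CC)Oc2c(OC)cc(C#C)cc2OC)ccc1O[Si](C(C)C)(C(C)C)C(C)C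
F5 | step 11 | (2S,3R)-2-(4-ethynyl-2,6-dimethoxyphenoxy)-3-{3-methoxy-4-[(triisopropylsilyl)oxy]phenyl}-3-[(triethylsilyl)oxy]propan-1-ol | COc1cc([C@@H](O[Si](CC)(CC)CC)[C@H](CO)Oc2c(OC)cc(C#C)cc2OC)ccc1O[Si](C(C)C)(C(C)C)C(C)C
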